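I began from late times and counted the charge. One substrate makes one target and the solid first nucleophile stands at 1.30 equiv, so substrate is the limiting reagent, and the charge points to 3.0 mM of target in autumn and 100 mM in winter. In each flask substrate opens reversibly to an intermediate. The first nucleophile, coming slowly out of its solid, captures the intermediate to give target. The second nucleophile, coming slowly out of a held gas, captures it to give the other capture product, and the intermediate also decays to side product.

    substrate ⇌ intermediate (K1 = 0.16, k1 = 0.22 /s)
    first nucleophile + intermediate → target (k2 = 71 /M/s)
    second nucleophile + intermediate → other capture product (k3 = 2800 /M/s)
    intermediate → side product (k4 = 0.032 /s)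
    solid first nucleophile ⇌ first nucleophile, rate k5*(cs5 - [first nucleophile]) while solid is left; crystals form when [first nucleophile] > cs5 (cs5 = 7.4 mM, k5 = 0.011 /s)
    gas ⇌ second nucleophile, rate k6*(csat - [second nucleophile]) (k6 = 0.029 /s, csat = 2.7 mM)

| setting | autumn | spring | midnight | winter |
|---|---|---|---|---|
| substrate | 3.0 mM | 10 mM | 30 mM | 100 mM |
| solid first nucleophile | 1.30 equiv | 1.30 equiv | 1.30 equiv | 1.30 equiv |
| gas | 2.7 mM (held) | 2.7 mM (held) | 2.7 mM (held) | 2.7 mM (held) |
| time | 100 s | 100 s | 100 s | 100 s |

- [target] at the end for autumn, spring, midnight, winter, in this order
- how the row runs (falls, then rises / rises, then falls / falls all the way / hardly changes / rises all the way)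

- given per volume of solution although it is solid: solid first nucleophile
- at the start none of second nucleophile is dissolved
- at the start none of the solid first nucleophile is in solution
- "hardly changes" means that all values lie within two and a half points (for a concentration: within two and a half percent of the largest)
- run time (autumn): 100 s

But the run is short, so my second way counted delivery. I took the supply ceiling, the dissolution coefficient times the solubility times the run time, 8.14 mM, which is what the solid delivers into a solution kept empty while solid is left. In winter this lies far below the charge, and delivering an amount equal to the substrate charge takes 1230 s, so there the charge way cheats. Was the ceiling reached? Taking substrate and intermediate at equilibrium on the whole charge, I put winter's intermediate near 13.8 mM. It catches a dissolved first nucleophile within 1.02 s, much sooner than the 90.9 s of dissolving. So I expected winter's target just under the ceiling.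

In autumn the ways part the other way: the ceiling exceeds the charge, so the ceiling cheats, and the charge is no guide either. On the same equilibrium I put the autumn intermediate near 0.414 mM, and at that amount it catches second nucleophile far faster than gas delivers it. So the gas should use up the autumn charge in about 38.3 s. Letting the intermediate fall in a line over that time while first nucleophile rises in a line, I reckoned 0.585 mM of target in autumn. The flasks between I left unreckoned.

The forecast gave 0.45 mM, 2 mM, 6.4 mM and 7.85 mM, a row that rises all the way. It held that at high substrate “the intermediate lasts the full run and captures the first nucleophile as fast as it dissolves”, near about 8 mM.

The simulation gave 0.361 mM, 2.71 mM, 6.79 mM and 7.86 mM, a row that rises all the way.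

Winter's 7.86 mM stands at 96.6% of the supply ceiling of 8.14 mM. In midnight the target of 6.79 mM and the 0.838 mM of first nucleophile still dissolved at 100 s together come to 93.7% of the same ceiling. Autumn's 0.361 mM lies far below that ceiling, and there the slowness of the transfer of gas to second nucleophile is the largest single effect on the target, and it works in the target's favour: in the autumn run with that slowness taken away, the target fell to 0.0118 mM.

The numbers of this flask were set for the occasion, and the outcome is calculated.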